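## Retrosynthetic overview

Numbering: C1 = ester carbonyl; oxolane ring = O, C5–C8; C9≡C10; C11=C12; C13–C16 = (CH2)4; C17=C18; C19=C20(Br).
1. C12–C13 is cut last. The enabling feature is the (E)-enyne C9≡C10–C11=C12 on ring carbon C8: its outer carbon C12 bears one H and the unbranched primary CH2-13. That is the syn H/alkyl adduct of a terminal buta-1,3-diynyl group, so the target splits into a diynyl-oxolane, a hydride and a primary C13–C20 triflate, joined by a three-component copper hydride hydroalkylation.
2. Diynyl-oxolane: C10–C11 by Cadiot–Chodkiewicz coupling, and C9≡C10 by Ohira–Bestmann homologation of the C9 aldehyde.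
3. The only ring (oxolane) is formed early through the O–C8 bond, by trans-selective cobalt-catalysed aerobic cyclisation of the C5 carbinol onto C8=C9. The C3–C4 bond comes from an enantiopure epoxide (source of C5) and methyl propiolate.
4. Triflate: pent-4-enal, two Wittig olefinations (C17=C18 E, C19=C20 Z), then chemoselective hydroboration of C13=C14.

Key step: step 12

Assumption: (S)-2-(but-3-en-1-yl)oxirane is bought enantiopure, and the target is the 2,5-trans oxolane (5R,8S) that the SMILES encodes.

## Route

Step 1
Reactants: 1 (S)-2-(but-3-en-1-yl)oxirane; 2 methyl propiolate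
Product: 4 methyl (5S)-5-hydroxynon-8-en-2-ynoate, via lithium methyl propiolate 3 (not isolated)
Conditions: 2, n-BuLi, THF, −78 °C; BF3·OEt2; then 1, −78 °C; H2O
Reagents that add atoms: n-butyllithium, [Li]CCCC (lithium of 3 only)
Why: The BF3-promoted SN2 opening of a terminal epoxide by a lithium acetylide (Yamaguchi–Hirao alkynylation) occurs at the unsubstituted carbon C4, so the C5 stereocentre of 1 is carried over unchanged, and the linear C2≡C3 unit keeps the 5-hydroxy ester from lactonising.

Step 2
Reactants: 4 methyl (5S)-5-hydroxynon-8-en-2-ynoate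
Product: 5 methyl 4-[(2S,5S)-5-(hydroxymethyl)oxolan-2-yl]but-2-ynoate (2,5-trans)
Conditions: Co(modp)2 (10 mol %; modp = 1-morpholinocarbamoyl-4,4-dimethylpentane-1,3-dionato), t-BuOOH (10 mol %), O2 (1 atm), i-PrOH, 55 °C
Reagents that add atoms: dioxygen, O=O
Why: The Mukaiyama aerobic oxidative cyclisation of a pent-4-en-1-ol closes the O–C8 bond in 5-exo-trig mode and oxygenates C9, and the C5 side chain sits pseudo-equatorial in the closing transition state, so the new C8 stereocentre is set trans to C5 by substrate control.

Step 3
Reactants: 5 methyl 4-[(2S,5S)-5-(hydroxymethyl)oxolan-2-yl]but-2-ynoate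
Product: 6 methyl 4-[(2R,5S)-5-(hydroxymethyl)oxolan-2-yl]butanoate
Conditions: H2 (1 atm), Pd/C, EtOAc, rt
Reagents that add atoms: none
Why: Heterogeneous catalytic hydrogenation saturates the alkynoate, the only reducible group present, and touches no stereocentre (the ring C2 descriptor changes from S to R through CIP priorities only).

Step 4
Reactants: 6 methyl 4-[(2R,5S)-5-(hydroxymethyl)oxolan-2-yl]butanoate
Product: 7 methyl 4-[(2R,5S)-5-formyloxolan-2-yl]butanoate
Conditions: TEMPO (10 mol %), PhI(OAc)2, CH2Cl2, rt
Reagents that add atoms: none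
Why: The oxoammonium (TEMPO/PhI(OAc)2) oxidation of a primary alcohol stops at the aldehyde under nearly neutral conditions, so the α-alkoxy stereocentre C8 should not epimerise.

Step 5
Reactants: 7 methyl 4-[(2R,5S)-5-formyloxolan-2-yl]butanoate
Product: 8 methyl 4-[(2R,5S)-5-ethynyloxolan-2-yl]butanoate
Conditions: dimethyl (1-diazo-2-oxopropyl)phosphonate, K2CO3, MeOH, 0 °C to rt
Reagents that add atoms: Ohira–Bestmann reagent, CC(=O)C(=[N+]=[N-])P(=O)(OC)OC
Why: The Ohira–Bestmann variant of the Seyferth–Gilbert homologation turns the aldehyde into the terminal alkyne (C10 added) under mild carbonate conditions in which methanolysis of the methyl ester is degenerate and C8 is retained.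

Step 6
Reactants: 8 methyl 4-[(2R,5S)-5-ethynyloxolan-2-yl]butanoate; 9 (bromoethynyl)triisopropylsilane
Product: 10 methyl 4-[(2R,5S)-5-[4-(triisopropylsilyl)buta-1,3-diyn-1-yl]oxolan-2-yl]butanoate
Conditions: CuCl (10 mol %), NH2OH·HCl (10 mol %), n-BuNH2, H2O/Et2O, 0 °C
Reagents that add atoms: none
Why: In the Cadiot–Chodkiewicz coupling the copper acetylide of 8 attacks bromoalkyne 9 to give the unsymmetrical diyne selectively, and the short cold exposure to the amine spares the methyl ester.

Step 7
Reactants: 10 methyl 4-[(2R,5S)-5-[4-(triisopropylsilyl)buta-1,3-diyn-1-yl]oxolan-2-yl]butanoate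
Product: 11 methyl 4-[(2R,5S)-5-(buta-1,3-diyn-1-yl)oxolan-2-yl]butanoate
Conditions: TBAF, AcOH, THF, 0 °C; product kept in solution and used at once
Reagents that add atoms: none
Why: Fluoride-induced protodesilylation of the diynylsilane is easy because the diynyl anion is a good leaving group, and the acetic acid buffer protects the ester and the sensitive terminal diyne from base.

Step 8
Reactants: 12 pent-4-enal
Product: 13 (2E)-hepta-2,6-dienal
Conditions: Ph3P=CHCHO, toluene, 80 °C
Reagents that add atoms: (triphenylphosphoranylidene)acetaldehyde, O=CC=P(c1ccccc1)(c1ccccc1)c1ccccc1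
Why: The Wittig olefination with a stabilised ylide should give the (E)-enal (C17=C18) under thermodynamic control of the oxaphosphetane.

Step 9
Reactants: 13 (2E)-hepta-2,6-dienal
Product: 14 (1Z,3E)-1-bromoocta-1,3,7-triene
Conditions: [Ph3PCH2Br]Br, KOt-Bu, THF, −78 °C; then 13, −78 °C
Reagents that add atoms: (bromomethyl)triphenylphosphonium bromide, BrC[P+](c1ccccc1)(c1ccccc1)c1ccccc1.[Br-]
Why: The Wittig olefination with the non-stabilised α-bromo ylide (bromo analogue of the Stork–Zhao reaction) runs through the kinetic cis-oxaphosphetane and should set the (Z)-C19=C20 bromide without touching the (E)-alkene.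

Step 10
Reactants: 14 (1Z,3E)-1-bromoocta-1,3,7-triene
Product: 16 (5E,7Z)-8-bromoocta-5,7-dien-1-ol, via B-alkyl-9-BBN adduct 15 (not isolated)
Conditions: 9-BBN-H (1.05 equiv), THF, 0 °C to rt; then 30 % H2O2, aq. NaOAc, 0 °C
Reagents that add atoms: hydrogen peroxide, OO; 9-borabicyclo[3.3.1]nonane, B1C2CCCC1CCC2 (boryl group of 15 only)
Why: In the Brown hydroboration–oxidation 9-BBN strongly prefers the isolated monosubstituted alkene C13=C14 over the conjugated, halogen-deactivated 1,2-disubstituted diene, places boron on C13, and the acetate-buffered oxidation avoids dehydrobromination.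

Step 11
Reactants: 16 (5E,7Z)-8-bromoocta-5,7-dien-1-ol
Product: 17 (5E,7Z)-8-bromoocta-5,7-dien-1-yl trifluoromethanesulfonate
Conditions: Tf2O, 2,6-lutidine, CH2Cl2, −78 °C; cold filtration through silica, used at once
Reagents that add atoms: triflic anhydride, O=S(=O)(OS(=O)(=O)C(F)(F)F)C(F)(F)F
Why: O-Sulfonylation of a primary alcohol with triflic anhydride and a hindered pyridine base is fast at low temperature and leaves the bromodiene untouched.

Step 12
Reactants: 11 methyl 4-[(2R,5S)-5-(buta-1,3-diyn-1-yl)oxolan-2-yl]butanoate; 17 (5E,7Z)-8-bromoocta-5,7-dien-1-yl trifluoromethanesulfonate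
Product: 19 methyl 4-[(2R,5S)-5-[(3E,9E,11Z)-12-bromododeca-3,9,11-trien-1-yn-1-yl]oxolan-2-yl]butanoate, via alkenylcopper complex 18 (not isolated)
Conditions: (IPr)CuOTf (10 mol %; IPr = 1,3-bis(2,6-diisopropylphenyl)imidazol-2-ylidene), (Me2HSi)2O, CsF, 1,4-dioxane, 40 °C
Reagents that add atoms: (IPr)CuOTf, CC(C)c1cccc(C(C)C)c1-n1cc[n+](-c2c(C(C)C)cccc2C(C)C)c1[Cu-]OS(=O)(=O)C(F)(F)F (copper–carbene unit of 18 only)
Why: Proposed new method: CsF turns (IPr)CuOTf into (IPr)CuF, the silane converts this into (IPr)CuH, the hydride adds syn across the terminal C11≡C12 bond of 11 with copper on the unhindered terminal carbon C12 to give alkenylcopper 18, and fluoride-assisted SN2 attack of 18 on the primary carbon C13 of triflate 17 forms the C12–C13 bond with retention at C12 and returns the copper to the cycle. The closest known reaction type is the copper hydride catalysed anti-Markovnikov hydroalkylation of terminal alkyl- and arylacetylenes with primary alkyl triflates, silane and CsF, which gives (E)-alkenes only but has not been shown on a terminal conjugated 1,3-diyne. No ring is closed and no tetrahedral stereocentre is made: the one new stereoelement, the (E)-C11=C12 double bond, is controlled by the syn hydrocupration followed by stereoretentive alkylation, while C5 and C8 are remote spectators. The step needs site selectivity for C11≡C12 over C9≡C10, over the enyne of the product and over the bromodiene, and this is secured by the bulky IPr ligand, which accepts only the single monosubstituted π bond, the inner alkyne being flanked by the branched ring carbon C8 and both diene double bonds being 1,2-disubstituted. It also needs a two-electron, palladium- and nickel-free C–C bond formation, because a radical at C13 would be a hex-5-enyl radical that closes onto C17=C18 and a zerovalent group-10 metal would insert into the C20–Br bond; the copper cycle meets both demands and tolerates the methyl ester. In one operation three components (diyne, hydride, triflate) are joined, the diyne is brought to the enyne oxidation level, the alkene geometry is set and the complete C20 skeleton of 19 is finished without any protecting group.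

## Compound list

1 | (S)-2-(but-3-en-1-yl)oxirane | C=CCC[C@H]1CO1 | starting material
2 | methyl propiolate | C#CC(=O)OC | starting material
3 | lithium methyl propiolate (methyl 3-lithioprop-2-ynoate) | [Li]C#CC(=O)OC | intermediate
4 | methyl (5S)-5-hydroxynon-8-en-2-ynoate | COC(=O)C#CC[C@@H](O)CCC=C | intermediate
5 | methyl 4-[(2S,5S)-5-(hydroxymethyl)oxolan-2-yl]but-2-ynoate (trans) | COC(=O)C#CC[C@@H]1CC[C@@H](CO)O1 | intermediate
6 | methyl 4-[(2R,5S)-5-(hydroxymethyl)oxolan-2-yl]butanoate (trans) | COC(=O)CCC[C@@H]1CC[C@@H](CO)O1 | intermediate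
7 | methyl 4-[(2R,5S)-5-formyloxolan-2-yl]butanoate | COC(=O)CCC[C@@H]1CC[C@@H](C=O)O1 | intermediate
8 | methyl 4-[(2R,5S)-5-ethynyloxolan-2-yl]butanoate | COC(=O)CCC[C@@H]1CC[C@@H](C#C)O1 | intermediate
9 | (bromoethynyl)triisopropylsilane | BrC#C[Si](C(C)C)(C(C)C)C(C)C | starting material
10 | methyl 4-[(2R,5S)-5-[4-(triisopropylsilyl)buta-1,3-diyn-1-yl]oxolan-2-yl]butanoate | COC(=O)CCC[C@@H]1CC[C@@H](C#CC#C[Si](C(C)C)(C(C)C)C(C)C)O1 | intermediate
11 | methyl 4-[(2R,5S)-5-(buta-1,3-diyn-1-yl)oxolan-2-yl]butanoate | COC(=O)CCC[C@@H]1CC[C@@H](C#CC#C)O1 | intermediate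
12 | pent-4-enal | C=CCCC=O | starting material
13 | (2E)-hepta-2,6-dienal | C=CCC/C=C/C=O | intermediate
14 | (1Z,3E)-1-bromoocta-1,3,7-triene | C=CCC/C=C/C=C\Br | intermediate
15 | 9-[(5E,7Z)-8-bromoocta-5,7-dien-1-yl]-9-borabicyclo[3.3.1]nonane | B1(CCCC/C=C/C=C\Br)C2CCCC1CCC2 | intermediate
16 | (5E,7Z)-8-bromoocta-5,7-dien-1-ol | OCCCC/C=C/C=C\Br | intermediate
17 | (5E,7Z)-8-bromoocta-5,7-dien-1-yl trifluoromethanesulfonate | FC(F)(F)S(=O)(=O)OCCCC/C=C/C=C\Br | intermediate
18 | (IPr)Cu–C12 (E)-alkenylcopper complex of the enynyl-oxolane ester | COC(=O)CCC[C@@H]1CC[C@@H](C#C/C=C/[Cu-]c2n(-c3c(C(C)C)cccc3C(C)C)cc[n+]2-c2c(C(C)C)cccc2C(C)C)O1 | intermediate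
19 | methyl 4-[(2R,5S)-5-[(3E,9E,11Z)-12-bromododeca-3,9,11-trien-1-yn-1-yl]oxolan-2-yl]butanoate | COC(=O)CCC[C@@H]1CC[C@@H](C#C/C=C/CCCC/C=C/C=C\Br)O1 | target

## Step count and risks

Total step count: 12. Longest linear sequence: 8 (steps 1–7 and 12).

**Step 12 (labelled step).**
- What may go wrong:
  - The acidic diyne C–H may be metalated to an unreactive copper diynide.
  - Hydrocupration may occur with reversed regiochemistry.
  - The product enyne may be reduced further.
  - Fluoride may cause dehydrobromination of the (Z)-bromodiene.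
- Fallback (known chemistry): it sets out from 11 and from borane 15, made from 14 as in step 10 but without the oxidation, and it returns at 19. Diyne 11 would be hydrozirconated at the terminal alkyne with Cp2Zr(H)Cl (THF, 0 °C) to the (E)-alkenylzirconocene chloride F1. This would be iodinated in the same flask with I2 to the (E)-iodoenyne F2. A B-alkyl Suzuki–Miyaura coupling of F2 with 15 (Pd(dppf)Cl2, AsPh3, Cs2CO3, DMF/THF/H2O, rt) forms the same C12–C13 bond with retention. Oxidative addition of zerovalent palladium into the activated C–I bond should outrun that into the C20–Br bond at room temperature.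

**Step 2.**
- What may go wrong:
  - The cobalt-catalysed oxidation may be slow or unselective, with attack of the oxidising species on the propargylic C4 methylene or on the electron-poor alkyne.
  - The trans selectivity may be incomplete.
- Fallback: it sets out from 4 and returns at 5, replacing the radical oxidation by a polar epoxide opening.
  - mCPBA (CH2Cl2, 0 °C) would epoxidise only the electron-rich terminal alkene to the epoxide F3, as both C8 epimers.
  - Hydrolytic kinetic resolution with (R,R)-(salen)Co(OAc) and water (the catalyst enantiomer that by the usual correlation consumes the (S)-configured terminal epoxide) would leave the (8R)-epoxide F4 and convert the other epimer into the separable triol F5.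
  - Camphorsulfonic acid (cat., CH2Cl2) would then close F4 by 5-exo-tet attack of the C5 hydroxyl on C8 with inversion, giving trans-5.

**Step 9.**
- What may go wrong:
  - Erosion of the Z selectivity may give a geometric isomer that is hard to remove.
  - The base may induce loss of HBr from the product.
- Fallback: it sets out from 13 and returns at 14. Ramirez olefination (CBr4, PPh3, CH2Cl2, 0 °C) would give the dibromotriene F6. The Pd(PPh3)4-catalysed hydrogenolysis with Bu3SnH (toluene, rt) removes selectively the less hindered bromine trans to the chain, so the (Z)-bromide is set by catalyst-controlled site selectivity instead of by ylide kinetics.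

## Further compounds

F1 | step 12 | chlorobis(cyclopentadienyl)[(E)-enynyl]zirconium derived from 11 (Zr on C12) | COC(=O)CCC[C@@H]1CC[C@@H](C#C/C=C/[Zr](Cl)(C2C=CC=C2)C2C=CC=C2)O1
F2 | step 12 | methyl 4-[(2R,5S)-5-[(E)-4-iodobut-3-en-1-yn-1-yl]oxolan-2-yl]butanoate | COC(=O)CCC[C@@H]1CC[C@@H](C#C/C=C/I)O1
F3 | step 2 | methyl (5S)-5-hydroxy-7-(oxiran-2-yl)hept-2-ynoate (both C8 epimers) | COC(=O)C#CC[C@@H](O)CCC1CO1
F4 | step 2 | methyl (5S)-5-hydroxy-7-[(2R)-oxiran-2-yl]hept-2-ynoate | COC(=O)C#CC[C@@H](O)CC[C@@H]1CO1
F5 | step 2 | methyl (5S,8S)-5,8,9-trihydroxynon-2-ynoate | COC(=O)C#CC[C@@H](O)CC[C@H](O)CO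
F6 | step 9 | (3E)-1,1-dibromoocta-1,3,7-triene | C=CCC/C=C/C=C(Br)Br
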